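**Plan**

- Retrosynthetic cuts, in order: the C3–CHO bond of ring A; the C1–C6 bond of ring A; the depside C(=O)–O bond; two C–C bonds of an eight-carbon chain.
- What permits the ring A cut: ring A carries oxygen at C2 and C4, methyl at C6 and the acyl carbon at C1. This is the orsellinate pattern that results when C2 of a 3,5,7-trioxooctanoyl chain closes on its C7 ketone.
- Forward, ring B is bought: methyl 2,4-dihydroxy-3,6-dimethylbenzoate becomes the 2-O-methyl-4-hydroxy phenol 4 (benzyl on O4, methyl on O2, benzyl off). In parallel the trimethyldioxinone is acetylated twice to diketo-dioxinone 9.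
- Heating 9 with 4 joins the chain to ring B through the ester oxygen. Ring A, the only ring formed, then closes on the aryl ester by aldol condensation, and formylation at C3 finishes the route.
- Stereochemistry: the target has no stereocentre. The two sp3 centres of the transient aldol adduct disappear on aromatisation.

Key step: step 7

Remark: the target is achiral and its depside bonds rotate freely, so the given SMILES defines a single compound and no step has to set configuration. Compounds 1, 5, 6 and 8 are taken as purchased.

**Route**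

Step 1
Reactants: 1 methyl 2,4-dihydroxy-3,6-dimethylbenzoate
Product: 2 methyl 4-(benzyloxy)-2-hydroxy-3,6-dimethylbenzoate
Conditions: BnBr (1.05 equiv), K2CO3, acetone, reflux
Reagents that add atoms: benzyl bromide, BrCc1ccccc1
Why: Williamson etherification should occur at O4 only, because the C2 hydroxyl is hydrogen-bonded to the ester carbonyl and flanked by the ester and the C3 methyl.

Step 2
Reactants: 2 methyl 4-(benzyloxy)-2-hydroxy-3,6-dimethylbenzoate
Product: 3 methyl 4-(benzyloxy)-2-methoxy-3,6-dimethylbenzoate
Conditions: MeI (excess), K2CO3, DMF, 60 °C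
Reagents that add atoms: iodomethane, CI
Why: Williamson O-methylation of the chelated, hindered phenol should proceed under forcing conditions in a dipolar aprotic solvent, since no other acidic site remains.

Step 3
Reactants: 3 methyl 4-(benzyloxy)-2-methoxy-3,6-dimethylbenzoate
Product: 4 methyl 4-hydroxy-2-methoxy-3,6-dimethylbenzoate
Conditions: H2 (1 atm), 10% Pd/C, EtOAc, rt
Reagents that add atoms: none
Why: Catalytic hydrogenolysis cleaves the benzyl aryl ether and leaves the methyl ester and methyl ether untouched.

Step 4
Reactants: 5 2,2,6-trimethyl-4H-1,3-dioxin-4-one; 6 acetyl chloride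
Product: 7 2,2-dimethyl-6-(2-oxopropyl)-4H-1,3-dioxin-4-one
Conditions: LiHMDS (1.0 equiv), THF, −78 °C; then AcCl (0.5 equiv), −78 °C; aq NH4Cl
Reagents that add atoms: none
Why: γ-C-Acylation of the lithium dienolate of the dioxinone (a vinylogous Claisen condensation) is the standard entry to 6-(2-oxoalkyl)dioxinones, and the half equivalent of acid chloride leaves dienolate to absorb the more acidic proton of the product.

Step 5
Reactants: 7 2,2-dimethyl-6-(2-oxopropyl)-4H-1,3-dioxin-4-one; 8 N-methoxy-N-methylacetamide
Product: 9 6-(2,4-dioxopentyl)-2,2-dimethyl-4H-1,3-dioxin-4-one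
Conditions: LDA (2.2 equiv, commercial solution), THF, −78 °C; then 8 (1.1 equiv), −78 to −40 °C; 1 M HCl
Reagents that add atoms: none
Why: Double deprotonation gives the 1,3-dianion, whose terminal carbanion attacks the N-methoxy-N-methylamide in a Claisen-type acylation, and the chelated tetrahedral adduct persists until the acid quench so that no second addition occurs.

Step 6
Reactants: 9 6-(2,4-dioxopentyl)-2,2-dimethyl-4H-1,3-dioxin-4-one; 4 methyl 4-hydroxy-2-methoxy-3,6-dimethylbenzoate
Product: 11 methyl 2-methoxy-3,6-dimethyl-4-(3,5,7-trioxooctanoyloxy)benzoate, via diketo acylketene 10 (not isolated)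
Conditions: 4 (1.5 equiv), PhMe, 110 °C, 1 h; concentrate, use crude
Reagents that add atoms: none
Why: Retro-hetero-Diels–Alder fragmentation of the dioxinone expels acetone and the acylketene is captured by the phenol, the same acylketene acylation by which phenols are acetoacetylated with the trimethyldioxinone; the excess of 4 should let bimolecular capture outrun closure of the ketene onto its own enol oxygen.

Step 7
Reactants: 11 methyl 2-methoxy-3,6-dimethyl-4-(3,5,7-trioxooctanoyloxy)benzoate
Product: 13 methyl 4-(2,4-dihydroxy-6-methylbenzoyloxy)-2-methoxy-3,6-dimethylbenzoate, via cyclic aldol adduct 12 (not isolated)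
Conditions: Et3N (1.5 equiv)/AcOH (1.0 equiv), dry CH2Cl2, 0 °C to rt; then TFA (10 equiv), rt
Reagents that add atoms: none
Why: In the amine/acetate buffer the C2 methylene, flanked by the ester C1 and the C3 ketone, enolises and adds to the C7 methyl ketone to form the C2–C7 bond (C1–C6 of ring A) in aldol 12; TFA then eliminates the tertiary hydroxyl and the C3 and C5 carbonyls enolise to the resorcinol. The closest known reaction is the intramolecular aldol aromatisation of 3,5,7-trioxoalkanoate esters made by acylketene capture from diketo-dioxinones, the laboratory counterpart of orsellinate folding. Ring A closes in the 6-(enolexo)-exo-trig mode. No stereocentre is retained, since the two sp3 centres of 12 form without control and both vanish on aromatisation. The step needs the C2-to-C7 aldol to outrun C6-to-C1 Claisen closure and attack of the C5 enol oxygen on C1, both of which would expel the ring B phenoxide. The anhydrous, non-nucleophilic buffer keeps the chain largely as neutral enols with little free polyenolate, the C7 methyl ketone is the least hindered carbonyl, and C1 is a vinylogous carbonate in the enolised β-keto ester and is shielded by the C3 methyl of ring B.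

Step 8
Reactants: 13 methyl 4-(2,4-dihydroxy-6-methylbenzoyloxy)-2-methoxy-3,6-dimethylbenzoate
Product: 15 methyl 4-(3-formyl-2,4-dihydroxy-6-methylbenzoyloxy)-2-methoxy-3,6-dimethylbenzoate (2'-O-methylatranorin), via chloro(methoxy)methyl arene 14 (not isolated)
Conditions: Cl2CHOMe (1.2 equiv), TiCl4 (3 equiv), CH2Cl2, −10 to 0 °C; then ice-cold 1 M HCl
Reagents that add atoms: dichloromethyl methyl ether, COC(Cl)Cl; water, O
Why: Rieche formylation should go to C3 of ring A, because the titanium phenoxides at O2 and O4 deliver the electrophile between them and the C2-hydroxyl/ester chelate activates that site in resorcylates, while C5 is flanked by the C6 methyl and ring B is deactivated by its ester and acyloxy groups; aqueous acid then hydrolyses the α-chloro ether to the aldehyde.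

**Compound list**

1 | methyl 2,4-dihydroxy-3,6-dimethylbenzoate | COC(=O)c1c(C)cc(O)c(C)c1O | starting material
2 | methyl 4-(benzyloxy)-2-hydroxy-3,6-dimethylbenzoate | COC(=O)c1c(C)cc(OCc2ccccc2)c(C)c1O | intermediate
3 | methyl 4-(benzyloxy)-2-methoxy-3,6-dimethylbenzoate | COC(=O)c1c(C)cc(OCc2ccccc2)c(C)c1OC | intermediate
4 | methyl 4-hydroxy-2-methoxy-3,6-dimethylbenzoate | COC(=O)c1c(C)cc(O)c(C)c1OC | intermediate
5 | 2,2,6-trimethyl-4H-1,3-dioxin-4-one | CC1=CC(=O)OC(C)(C)O1 | starting material
6 | acetyl chloride | CC(Cl)=O | starting material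
7 | 2,2-dimethyl-6-(2-oxopropyl)-4H-1,3-dioxin-4-one | CC(=O)CC1=CC(=O)OC(C)(C)O1 | intermediate
8 | N-methoxy-N-methylacetamide | CON(C)C(C)=O | starting material
9 | 6-(2,4-dioxopentyl)-2,2-dimethyl-4H-1,3-dioxin-4-one | CC(=O)CC(=O)CC1=CC(=O)OC(C)(C)O1 | intermediate
10 | oct-1-ene-1,3,5,7-tetrone (diketo acylketene, formed in the flask) | CC(=O)CC(=O)CC(=O)C=C=O | intermediate
11 | methyl 2-methoxy-3,6-dimethyl-4-(3,5,7-trioxooctanoyloxy)benzoate | COC(=O)c1c(C)cc(OC(=O)CC(=O)CC(=O)CC(C)=O)c(C)c1OC | intermediate
12 | methyl 4-(2-hydroxy-2-methyl-4,6-dioxocyclohexane-1-carbonyloxy)-2-methoxy-3,6-dimethylbenzoate (cyclic aldol adduct, formed in the flask; racemic, both centres uncontrolled and erased in the same step) | COC(=O)c1c(C)cc(OC(=O)C2C(=O)CC(=O)CC2(C)O)c(C)c1OC | intermediate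
13 | methyl 4-(2,4-dihydroxy-6-methylbenzoyloxy)-2-methoxy-3,6-dimethylbenzoate | COC(=O)c1c(C)cc(OC(=O)c2c(C)cc(O)cc2O)c(C)c1OC | intermediate
14 | methyl 4-{3-[chloro(methoxy)methyl]-2,4-dihydroxy-6-methylbenzoyloxy}-2-methoxy-3,6-dimethylbenzoate (formed in the flask; racemic at the new CH, hydrolysed on work-up) | COC(=O)c1c(C)cc(OC(=O)c2c(C)cc(O)c(C(Cl)OC)c2O)c(C)c1OC | intermediate
15 | methyl 4-(3-formyl-2,4-dihydroxy-6-methylbenzoyloxy)-2-methoxy-3,6-dimethylbenzoate (2'-O-methylatranorin) | COC(=O)c1c(C)cc(OC(=O)c2c(C)cc(O)c(C=O)c2O)c(C)c1OC | target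

**Step count**

Total steps: 8. Longest linear sequence: 6 (steps 1, 2, 3, 6, 7, 8).

**Steps most likely to fail**

Step 7. The risk is loss of the ring B phenoxide, by Claisen closure of C6 onto C1 or by lactonisation of the C5 enol oxygen onto C1, before the aldol bond forms. The fallback sets out from 9 (with 4) and returns at 13; it makes the same ring bond while the ester is still locked in the dioxinone and forms the depside ester afterwards. Compound 9 is aromatised with Et3N in CH2Cl2 (the dioxinone C5 adds to the terminal ketone, then water is lost) to give 7-hydroxy-2,2,5-trimethyl-4H-1,3-benzodioxin-4-one F1. Benzylation (BnBr, K2CO3, acetone) gives 7-(benzyloxy)-2,2,5-trimethyl-4H-1,3-benzodioxin-4-one F2. Irradiation of F2 at 300 nm in CH2Cl2 in the presence of 4 releases acetone and an o-quinone ketene, which acylates the phenol to give methyl 4-[4-(benzyloxy)-2-hydroxy-6-methylbenzoyloxy]-2-methoxy-3,6-dimethylbenzoate F3. Hydrogenolysis (H2, Pd/C, EtOAc) then gives 13.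

Step 6. The risk is that the hindered, electron-poor phenol captures the acylketene too slowly, so that the ketene closes onto its own enol oxygen, or that the aryl ester reverts to the ketene at 110 °C. The fallback sets out from 9 and returns at 11. Compound 9 is heated in toluene (sealed tube, 110 °C) with a large excess of 2-methylpropane-2-thiol, a cheap trap that can be used far beyond what is sensible for 4, to give S-tert-butyl 3,5,7-trioxooctanethioate F4. The acyl group of F4 is then passed to 4 at room temperature with silver(I) trifluoroacetate in THF (thiophilic activation of a β-keto thioester toward O-nucleophiles), so that the aryl ester is made below the temperature at which it reverts.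

Step 8. The risk is formylation at C5 of ring A instead of C3, or Lewis-acid cleavage of the depside ester. The fallback sets out from 13 and returns at 15; it delivers the carbon by a sigmatropic shift instead of electrophilic substitution. Allylation at the unchelated O4 (allyl bromide, K2CO3, acetone, rt) gives methyl 4-[2-hydroxy-6-methyl-4-(prop-2-en-1-yloxy)benzoyloxy]-2-methoxy-3,6-dimethylbenzoate F5. Aromatic Claisen rearrangement (PhNEt2, 190 °C) should go to C3, where the C2-hydroxyl/ester chelate fixes the C3–C4 double bond, giving methyl 4-[2,4-dihydroxy-6-methyl-3-(prop-2-en-1-yl)benzoyloxy]-2-methoxy-3,6-dimethylbenzoate F6. Alkene isomerisation (RuClH(CO)(PPh3)3 cat., toluene, 80 °C) gives methyl 4-{2,4-dihydroxy-6-methyl-3-[(E)-prop-1-en-1-yl]benzoyloxy}-2-methoxy-3,6-dimethylbenzoate F7. Lemieux–Johnson cleavage (OsO4 cat., NaIO4, 2,6-lutidine, dioxane–water) then gives 15.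

**Further compounds**

F1 | step 7 | 7-hydroxy-2,2,5-trimethyl-4H-1,3-benzodioxin-4-one | Cc1cc(O)cc2OC(C)(C)OC(=O)c12
F2 | step 7 | 7-(benzyloxy)-2,2,5-trimethyl-4H-1,3-benzodioxin-4-one | Cc1cc(OCc3ccccc3)cc2OC(C)(C)OC(=O)c12
F3 | step 7 | methyl 4-[4-(benzyloxy)-2-hydroxy-6-methylbenzoyloxy]-2-methoxy-3,6-dimethylbenzoate | COC(=O)c1c(C)cc(OC(=O)c2c(C)cc(OCc3ccccc3)cc2O)c(C)c1OC
F4 | step 6 | S-tert-butyl 3,5,7-trioxooctanethioate | CC(=O)CC(=O)CC(=O)CC(=O)SC(C)(C)C
F5 | step 8 | methyl 4-[2-hydroxy-6-methyl-4-(prop-2-en-1-yloxy)benzoyloxy]-2-methoxy-3,6-dimethylbenzoate | COC(=O)c1c(C)cc(OC(=O)c2c(C)cc(OCC=C)cc2O)c(C)c1OC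
F6 | step 8 | methyl 4-[2,4-dihydroxy-6-methyl-3-(prop-2-en-1-yl)benzoyloxy]-2-methoxy-3,6-dimethylbenzoate | COC(=O)c1c(C)cc(OC(=O)c2c(C)cc(O)c(CC=C)c2O)c(C)c1OC
F7 | step 8 | methyl 4-{2,4-dihydroxy-6-methyl-3-[(E)-prop-1-en-1-yl]benzoyloxy}-2-methoxy-3,6-dimethylbenzoate | COC(=O)c1c(C)cc(OC(=O)c2c(C)cc(O)c(/C=C/C)c2O)c(C)c1OC
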